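The data come from a simulation with constants of no real substance, and the scatter is random.

Grey, blue, red, violet and ochre each take 14 mM of first end groups and 1.00 equiv of second end groups, and the decision is which way of bringing these amounts together to charge next.

| setting | north-west | south-east | north-east | grey | blue | red | violet | ochre |
|---|---|---|---|---|---|---|---|---|
| first end groups | 14 mM | 20 mM | 31 mM | 14 mM (fed, over 1.5 h) | 14 mM | 14 mM | 14 mM (fed, over 1.5 h) | 14 mM |
| second end groups | 1 equiv | 1 equiv | 1 equiv | 1.00 equiv | 1.00 equiv | 1.00 equiv | 1.00 equiv | 1.00 equiv (in portions, 5, over 1.5 h) |
| temperature | 95 °C | 110 °C | 95 °C |  | 110 °C |  | 110 °C | 110 °C |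
| remark | run made earlier | run made earlier | run made earlier | the addition at 90 °C, then warmed to 110 °C; the feed brings no volume worth counting | everything together at the start | everything together at the start at 90 °C, warmed to 110 °C at 1.5 h | all else is in the flask from the start; the feed brings no volume worth counting | first portion at the start, last at 1.5 h |
| time |  |  |  | 8.0 h | 8.0 h | 8.0 h | 8.0 h | 8.0 h |

| run | time / h | links / % | rings / % |
|---|---|---|---|
| north-west | 3.00 | 10.6 | 14.8 |
| north-west | 6.00 | 5.0 | 11.8 |
| north-west | 10.0 | 4.0 | 15.0 |
| north-west | 12.0 | 3.7 | 11.8 |
| north-west | 15.0 | 0 | 13.4 |
| south-east | 0.667 | 14.8 | 14.6 |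
| south-east | 2.00 | 7.7 | 15.4 |
| south-east | 4.00 | 3.2 | 14.5 |
| south-east | 6.00 | 0 | 16.0 |
| south-east | 8.00 | 0.8 | 15.8 |
| north-east | 1.33 | 11.9 | 8.2 |
| north-east | 4.00 | 4.7 | 6.2 |
| north-east | 8.00 | 2.8 | 7.8 |
| north-east | 12.0 | 0 | 8.6 |
| north-east | 15.0 | 0.9 | 8.7 |

(readings scatter by 1 percentage point)

- which flask leads in share of links in links plus rings ("all alike" within 1.5 percentage points) (grey / blue / red / violet / ochre / all alike)
- share of links in links plus rings at the end, grey
- share of links in links plus rings at the end, blue
- share of links in links plus rings at the end, red
- share of links in links plus rings at the end, violet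
- share of links in links plus rings at the end, ochre

- what was read earlier has a scatter of 1 percentage point, one standard deviation

Links are falling between the first two samples of each earlier run, so after those samples they can be treated as a store with a time constant, a pseudo-first-order decay. The north-west run reads 0.250 /h at 14 mM. The north-east run reads 0.348 /h at 31 mM, so the decay is faster at the higher charge. My own step is to scale the south-east reading in proportion to charge, which gives 0.343 /h at 110 °C and 14 mM. These rates are readings and carry the scatter of 1 percentage point.

The crossing is where the decay of links overtakes their making, and making need not stop there. My reckoning takes the end of the addition as its reference moment and multiplies the decay rate by the hours from that moment to the end. For links standing at 1.5 h in a flask at 110 °C, this count is 2.23; call it the link lifetimes remaining. In this reckoning, the part of those links that survives is the negative exponential of the count. Blue, counted from the start, has 2.74, and red, with its cool first stretch, has 2.61. The flasks with an addition have the smaller count, and by this reckoning links standing at that moment keep 1.67 times what links standing in blue at the start keep. So my choice is a flask with an addition rather than blue, though the count is the same for grey, violet and ochre and does not tell how many links each holds at that moment.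

The forecast named grey as leader, with grey 15%, blue 10%, red 14.5%, violet 10.5% and ochre 10.5%, holding that “The share therefore follows rings”.

The flasks give grey 17.5%, blue 7.32%, red 9.56%, violet 21.8% and ochre 0.600%, so violet leads.

    first end groups + second end groups → links (k = 0.0810 /M/s, Ea = 82.0 kJ/mol)
    first end groups + second end groups → rings, rate k2*[first end groups] as long as [second end groups] is above zero (k = 0.00100 /s, Ea = 101 kJ/mol)
    second end groups + links → over-reaction product (k = 0.0120 /M/s, Ea = 68.0 kJ/mol)
    2 first end groups → homo dimer (k = 0.320 /M/s, Ea = 62.0 kJ/mol)
    (constants at 110 °C)

Forecast and flask part at ochre, 10.5% against 0.600%. At 1.50 h, just before its last addition, ochre held 2.32% links, and the reckoning with 2.23 lifetimes leaves 0.249%, but ochre held less, 0.133% at 8.00 h. The neighbouring flask is ochre kept at 95 °C. With the cool rate 0.250 /h, its count is 1.63, so the reckoning lets 19.6% of the links standing at that moment survive, against 10.8% reckoned for ochre. That neighbour ended with 1.29% links, and its share was 7.23%.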